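**Plan**
1. Retrosynthesis: the ten benzyl ethers come off last. Ring C of the per-benzylated flavan 12 is then cut at C4–C3 and at O1–C2 together, leaving the ring A ortho-quinone methide 11 (already carrying the 5-O-gallate) and the (Z)-enol gallate 10 (ring B on C2, the 3-O-gallate on C3).
2. Enabling feature: O1, C8a, C4a and C4 form a 2-hydroxybenzyl unit on ring A that can be unmasked as the 1-oxadiene O=C8a–C4a=C4H2. C2–C3, with aryl on C2 and acyloxy on C3, sits at the oxidation level of an aryl enol ester, so a [4+2] cycloaddition builds ring C directly.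
3. Forward: ring A piece 6 from 2,4,6-trihydroxybenzaldehyde (steps 1, 3, 4) and the galloyl chloride 4 (step 2); ring B piece 10 from 3,4,5-tris(benzyloxy)benzaldehyde by alkyne homologation and Z-selective hydro-acyloxylation (steps 5, 6); ring C, the only ring made, in step 7; hydrogenolysis in step 8.
4. Stereochemistry: the 2,3-cis relationship is stored in the Z double bond of 10 (step 6) and transferred suprafacially in step 7. The absolute (2R,3R) configuration comes from the chiral Brønsted acid of step 7.
5. Benzyl ethers are the only helper groups; both gallate esters are in place before ring C is made.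

Key step: step 7

Assumption: one enantiomer of the catalyst is taken to deliver the (2R,3R) adduct; the sense of induction is not assigned in advance.

**Step 1**
Reactants: 1 2,4,6-trihydroxybenzaldehyde
Product: 2 4-(benzyloxy)-2,6-dihydroxybenzaldehyde
Conditions: BnBr (1.0 equiv), CsHCO3 (1.1 equiv), MeCN, 60 °C
Reagents that add atoms: benzyl bromide, BrCc1ccccc1
Why: Williamson ether synthesis; the 4-OH is para to the formyl group, the most acidic hydroxyl and the only one outside the OH···O=C chelate, so a weak base should alkylate it selectively.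

**Step 2**
Reactants: 3 3,4,5-tris(benzyloxy)benzoic acid
Product: 4 3,4,5-tris(benzyloxy)benzoyl chloride
Conditions: (COCl)2 (1.2 equiv), DMF (cat.), CH2Cl2, 0 °C to rt, then evaporation
Reagents that add atoms: oxalyl chloride, ClC(=O)C(=O)Cl
Why: acid chloride formation through the catalytic Vilsmeier-type chloroiminium species; the benzyl ethers are inert.

**Step 3**
Reactants: 2 4-(benzyloxy)-2,6-dihydroxybenzaldehyde; 4 3,4,5-tris(benzyloxy)benzoyl chloride
Product: 5 5-(benzyloxy)-2-formyl-3-hydroxyphenyl 3,4,5-tris(benzyloxy)benzoate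
Conditions: 4 (1.0 equiv, slow addition), Et3N (1.1 equiv), DMAP (5 mol %), CH2Cl2, −20 to 0 °C
Reagents that add atoms: none
Why: DMAP-catalysed O-acylation of a phenol; the two hydroxyls of 2 are equivalent, and after the first acylation the remaining one is locked in the hydrogen bond to the formyl group and flanked on both sides, so the reaction should stop at the mono-ester.

**Step 4**
Reactants: 5 5-(benzyloxy)-2-formyl-3-hydroxyphenyl 3,4,5-tris(benzyloxy)benzoate
Product: 6 5-(benzyloxy)-3-hydroxy-2-(hydroxymethyl)phenyl 3,4,5-tris(benzyloxy)benzoate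
Conditions: NaBH(OAc)3 (2.5 equiv), AcOH/THF 1:5, 0 °C to rt; pH 7 phosphate buffer work-up
Reagents that add atoms: none
Why: hydroxyl-directed triacetoxyborohydride reduction (Saksena–Evans type), in which the phenol exchanges onto boron and delivers hydride to the neighbouring formyl group; the acidic medium never generates a free benzylic alkoxide, so the O-to-O shift of the adjacent aryl gallate is suppressed, and the esters and benzyl ethers are inert to this reagent.

**Step 5**
Reactants: 7 3,4,5-tris(benzyloxy)benzaldehyde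
Product: 9 1,2,3-tris(benzyloxy)-5-ethynylbenzene, via diazoalkene 8 (not isolated)
Conditions: dimethyl (1-diazo-2-oxopropyl)phosphonate (1.3 equiv), K2CO3 (2 equiv), MeOH/THF 1:1, 0 °C to rt
Reagents that add atoms: dimethyl (1-diazo-2-oxopropyl)phosphonate (Ohira–Bestmann reagent), CC(=O)C(=[N+]=[N-])P(=O)(OC)OC
Why: Seyferth–Gilbert homologation in the Ohira–Bestmann variant; olefination gives the diazoalkene 8, which loses N2, and a 1,2-hydrogen shift in the alkylidene carbene gives the terminal alkyne.

**Step 6**
Reactants: 9 1,2,3-tris(benzyloxy)-5-ethynylbenzene; 3 3,4,5-tris(benzyloxy)benzoic acid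
Product: 10 (Z)-2-[3,4,5-tris(benzyloxy)phenyl]ethenyl 3,4,5-tris(benzyloxy)benzoate
Conditions: [RuCl2(p-cymene)]2 (1 mol %), P(4-ClC6H4)3 (3 mol %), DMAP (4 mol %), toluene, 60 °C
Reagents that add atoms: none
Why: ruthenium-catalysed anti-Markovnikov hydro-acyloxylation of a terminal alkyne through a ruthenium vinylidene; the carboxylate adds to the metal-bound carbon and protonolysis of the alkenyl ruthenium species should release the Z enol ester, which fixes the geometry that becomes the 2,3-cis relationship.

**Step 7**
Reactants: 6 5-(benzyloxy)-3-hydroxy-2-(hydroxymethyl)phenyl 3,4,5-tris(benzyloxy)benzoate; 10 (Z)-2-[3,4,5-tris(benzyloxy)phenyl]ethenyl 3,4,5-tris(benzyloxy)benzoate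
Product: 12 (2R,3R)-7-(benzyloxy)-2-[3,4,5-tris(benzyloxy)phenyl]-3,4-dihydro-2H-chromene-3,5-diyl bis[3,4,5-tris(benzyloxy)benzoate], via ortho-quinone methide 11 (not isolated)
Conditions: 3,3'-bis(2,4,6-triisopropylphenyl)-1,1'-binaphthyl-2,2'-diyl N-triflylphosphoramide (10 mol %; the enantiomer that gives the (2R,3R) adduct), 10 (1.5 equiv), 6 added over 6 h, PhCF3, Na2SO4, −20 °C
Reagents that add atoms: none
Why: Proposed new method: the chiral acid ionises the benzylic C–OH of 6 (pushed by the para-benzyloxy and ortho-hydroxy groups) to the ortho-quinone methide 11, which stays hydrogen-bonded or ion-paired to the catalyst and adds as a 1-oxadiene (O=C8a–C4a=C4H2) across the electron-rich C2=C3 bond of 10 in an inverse-electron-demand oxa-Diels–Alder reaction. The closest known reaction type is the chiral phosphoric acid or N-triflylphosphoramide catalysed [4+2] cycloaddition of ortho-quinone methides, made in situ from 2-hydroxybenzyl alcohols, with styrenes and enol derivatives to give 2-arylchromans; new here are the unsubstituted methide carbon and the (Z)-2-acyloxystyrene as dienophile. Ring C is the only ring closed, by an intermolecular, concerted but asynchronous [4+2] cycloaddition in which the C4–C3 bond leads and the O1–C2 bond follows. C2 and C3 receive their relative configuration from the Z geometry of 10, because both new bonds form on the same face of the alkene (suprafacial addition, aryl and acyloxy remain cis), and their absolute configuration from the catalyst, whose 3,3'-aryl groups should leave one face of bound 11 open to only one enantiotopic face of 10. The step needs regioselectivity (methide carbon to C3, oxygen to C2), which the 3,4,5-tris(benzyloxy)phenyl group secures by stabilising the positive charge that builds up at C2 far better than the weakly donating acyloxy group could at C3, and chemoselectivity against self-condensation of 11, which the slow addition of 6 to an excess of 10 and the electron-withdrawing 5-O-acyl group on ring A secure. Both ester types and all benzyl ethers should be inert to the catalytic acid at −20 °C.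

**Step 8**
Reactants: 12 (2R,3R)-7-(benzyloxy)-2-[3,4,5-tris(benzyloxy)phenyl]-3,4-dihydro-2H-chromene-3,5-diyl bis[3,4,5-tris(benzyloxy)benzoate]
Product: 13 epigallocatechin 3,5-digallate, (2R,3R)-7-hydroxy-2-(3,4,5-trihydroxyphenyl)-3,4-dihydro-2H-chromene-3,5-diyl bis(3,4,5-trihydroxybenzoate)
Conditions: H2 (1 atm), Pd(OH)2/C (20 wt %), THF/EtOAc 1:1, rt, degassed solvents
Reagents that add atoms: none
Why: hydrogenolysis of the ten benzyl ethers; the neutral, non-nucleophilic medium should leave both gallate esters in place (no acyl migration or transesterification) and should not epimerise C2 or C3.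

**Compound list**
1 | 2,4,6-trihydroxybenzaldehyde | O=Cc1c(O)cc(O)cc1O | starting material
2 | 4-(benzyloxy)-2,6-dihydroxybenzaldehyde | O=Cc1c(O)cc(OCc2ccccc2)cc1O | intermediate
3 | 3,4,5-tris(benzyloxy)benzoic acid | OC(=O)c1cc(OCc2ccccc2)c(OCc2ccccc2)c(OCc2ccccc2)c1 | starting material
4 | 3,4,5-tris(benzyloxy)benzoyl chloride | ClC(=O)c1cc(OCc2ccccc2)c(OCc2ccccc2)c(OCc2ccccc2)c1 | intermediate
5 | 5-(benzyloxy)-2-formyl-3-hydroxyphenyl 3,4,5-tris(benzyloxy)benzoate | O=Cc1c(O)cc(OCc2ccccc2)cc1OC(=O)c1cc(OCc2ccccc2)c(OCc2ccccc2)c(OCc2ccccc2)c1 | intermediate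
6 | 5-(benzyloxy)-3-hydroxy-2-(hydroxymethyl)phenyl 3,4,5-tris(benzyloxy)benzoate | OCc1c(O)cc(OCc2ccccc2)cc1OC(=O)c1cc(OCc2ccccc2)c(OCc2ccccc2)c(OCc2ccccc2)c1 | intermediate
7 | 3,4,5-tris(benzyloxy)benzaldehyde | O=Cc1cc(OCc2ccccc2)c(OCc2ccccc2)c(OCc2ccccc2)c1 | starting material
8 | 1,2,3-tris(benzyloxy)-5-(2-diazoethenyl)benzene (diazoalkene, not isolated) | [N-]=[N+]=C=Cc1cc(OCc2ccccc2)c(OCc2ccccc2)c(OCc2ccccc2)c1 | intermediate
9 | 1,2,3-tris(benzyloxy)-5-ethynylbenzene | C#Cc1cc(OCc2ccccc2)c(OCc2ccccc2)c(OCc2ccccc2)c1 | intermediate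
10 | (Z)-2-[3,4,5-tris(benzyloxy)phenyl]ethenyl 3,4,5-tris(benzyloxy)benzoate | O=C(O/C=C\c1cc(OCc2ccccc2)c(OCc2ccccc2)c(OCc2ccccc2)c1)c1cc(OCc2ccccc2)c(OCc2ccccc2)c(OCc2ccccc2)c1 | intermediate
11 | 3-(benzyloxy)-6-methylidene-5-oxocyclohexa-1,3-dien-1-yl 3,4,5-tris(benzyloxy)benzoate (ortho-quinone methide, not isolated) | C=C1C(=O)C=C(OCc2ccccc2)C=C1OC(=O)c1cc(OCc2ccccc2)c(OCc2ccccc2)c(OCc2ccccc2)c1 | intermediate
12 | (2R,3R)-7-(benzyloxy)-2-[3,4,5-tris(benzyloxy)phenyl]-3,4-dihydro-2H-chromene-3,5-diyl bis[3,4,5-tris(benzyloxy)benzoate] | O=C(Oc1cc(OCc3ccccc3)cc2c1C[C@@H](OC(=O)c1cc(OCc3ccccc3)c(OCc3ccccc3)c(OCc3ccccc3)c1)[C@@H](c1cc(OCc3ccccc3)c(OCc3ccccc3)c(OCc3ccccc3)c1)O2)c1cc(OCc2ccccc2)c(OCc2ccccc2)c(OCc2ccccc2)c1 | intermediate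
13 | epigallocatechin 3,5-digallate | O=C(Oc1cc(O)cc2c1C[C@@H](OC(=O)c1cc(O)c(O)c(O)c1)[C@@H](c1cc(O)c(O)c(O)c1)O2)c1cc(O)c(O)c(O)c1 | target

**Summary**
Total step count: 8. Longest linear sequence: 5 steps (1 → 2 → 5 → 6 → 12 → 13).

**Steps most likely to fail**

Step 7 (Proposed new method). What may go wrong: weak enantiofacial discrimination, because 10 offers the catalyst no hydrogen-bond donor. The acid may also open a stepwise ionic pathway (bond rotation in a C2 benzylic cation before ring closure, or Friedel–Crafts capture of 11 by an electron-rich arene) that erodes the cis relationship. Fallback: give up catalyst control and use the known uncatalysed thermal hetero-Diels–Alder reaction of ortho-quinone methides with styrene-type alkenes, followed by resolution. Setting out from 6 and 10, 6 is heated with an excess of 10 in toluene at 100–110 °C, where the acid-free conditions favour the concerted, Z-retaining pathway. This should give the racemic cis adduct, that is 12 together with its mirror image (2S,3S)-7-(benzyloxy)-2-[3,4,5-tris(benzyloxy)phenyl]-3,4-dihydro-2H-chromene-3,5-diyl bis[3,4,5-tris(benzyloxy)benzoate] F1. Preparative chromatography on a chiral stationary phase (amylose tris(3,5-dimethylphenylcarbamate), supercritical CO2/iPrOH) should separate the antipodes; F1 is discarded and the route is rejoined at 12.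

Step 4. What may go wrong: O-to-O shift of the aryl gallate onto the new benzylic oxygen with loss of the gallate, over-reduction to the ortho-methyl phenol through premature ortho-quinone methide formation, or no reduction of the chelated, deactivated formyl group. Fallback: take the phenol out of play before reducing. Setting out from 5, silylation (TBSCl, imidazole, DMF, rt) gives 5-(benzyloxy)-3-[(tert-butyldimethylsilyl)oxy]-2-formylphenyl 3,4,5-tris(benzyloxy)benzoate F2. With the chelate gone, BH3·THF at 0 °C reduces the formyl group through a neutral alkoxyborane, which has no alkoxide and so causes no acyl or silyl shift, to 5-(benzyloxy)-3-[(tert-butyldimethylsilyl)oxy]-2-(hydroxymethyl)phenyl 3,4,5-tris(benzyloxy)benzoate F3. HF·pyridine in THF at 0 °C removes the silyl group under acidic conditions and returns to the route at 6.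

Step 1. What may go wrong: poor regioselectivity of the mono-benzylation (competing alkylation of a 2-OH, double O-benzylation, C-benzylation of the phloroglucinol ring). Fallback: benzylate twice and remove the ortho benzyl group later by chelation. Setting out from 1, BnBr (2 equiv) and K2CO3 in DMF give 2,4-bis(benzyloxy)-6-hydroxybenzaldehyde F4, whose last hydroxyl is held by the formyl group. Acylation with 4 (Et3N, DMAP, CH2Cl2) gives 3,5-bis(benzyloxy)-2-formylphenyl 3,4,5-tris(benzyloxy)benzoate F5. MgBr2·OEt2 in toluene/Et2O should cleave only the benzyl ether ortho to the formyl group, through the magnesium chelate between the formyl and ether oxygens, and the route is rejoined at 5, by-passing 2.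

**Further compounds**
F1 | step 7 | (2S,3S)-7-(benzyloxy)-2-[3,4,5-tris(benzyloxy)phenyl]-3,4-dihydro-2H-chromene-3,5-diyl bis[3,4,5-tris(benzyloxy)benzoate] | O=C(Oc1cc(OCc3ccccc3)cc2c1C[C@H](OC(=O)c1cc(OCc3ccccc3)c(OCc3ccccc3)c(OCc3ccccc3)c1)[C@H](c1cc(OCc3ccccc3)c(OCc3ccccc3)c(OCc3ccccc3)c1)O2)c1cc(OCc2ccccc2)c(OCc2ccccc2)c(OCc2ccccc2)c1
F2 | step 4 | 5-(benzyloxy)-3-[(tert-butyldimethylsilyl)oxy]-2-formylphenyl 3,4,5-tris(benzyloxy)benzoate | O=Cc1c(O[Si](C)(C)C(C)(C)C)cc(OCc2ccccc2)cc1OC(=O)c1cc(OCc2ccccc2)c(OCc2ccccc2)c(OCc2ccccc2)c1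
F3 | step 4 | 5-(benzyloxy)-3-[(tert-butyldimethylsilyl)oxy]-2-(hydroxymethyl)phenyl 3,4,5-tris(benzyloxy)benzoate | OCc1c(O[Si](C)(C)C(C)(C)C)cc(OCc2ccccc2)cc1OC(=O)c1cc(OCc2ccccc2)c(OCc2ccccc2)c(OCc2ccccc2)c1
F4 | step 1 | 2,4-bis(benzyloxy)-6-hydroxybenzaldehyde | O=Cc1c(O)cc(OCc2ccccc2)cc1OCc1ccccc1
F5 | step 1 | 3,5-bis(benzyloxy)-2-formylphenyl 3,4,5-tris(benzyloxy)benzoate | O=Cc1c(OCc2ccccc2)cc(OCc2ccccc2)cc1OC(=O)c1cc(OCc2ccccc2)c(OCc2ccccc2)c(OCc2ccccc2)c1
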